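**Plan**

1. Numbering: ring O1, C2, C3, C3a, C4 (C=O), C5 (OH), C6, C7, C7a; side chain C1′ (carbinol carbon) to C10′ (CO2H).
2. Cuts, late to early: C10′ acid → silyl-protected allylic alcohol; C5–OH → enolate oxidation; C1′–CH3 → methyl addition to a C1′ ketone; then the dihydrofuran ring at C3–C3a, C2–C3 and O1–C2 in one operation.
3. Enabling feature: in the ring O1–C2–C3–C3a–C7a, C3 is a lone CH2 between the central carbon of a cyclohexane-1,3-dione (C3a, flanked by C4 and C7a) and C2, which carries O1 and the C1′ carbonyl. C3 is therefore formaldehyde and C2 the halogen-bearing carbon of a bromomethyl ketone.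
4. C2 and C1′–C10′ with both methyl branches are geranylacetone (acetyl CH3 = C2, C=O = C1′, (E)-terminal CH3 = C10′), so the whole chain arrives in one piece.
5. Forward: chain oxidation, silylation and bromination; then the only ring-forming event, a three-component Knoevenagel/ammonium-ylide [4+1] annulation onto the six-membered dione; then C1′, C5 and C10′ are adjusted.
6. Stereochemistry: C2 from the cinchona ammonium group in the ring closure, C1′ from C2 (Felkin–Anh), C5 from a chiral N-sulfonyloxaziridine; both E-alkenes come from geranylacetone.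

Key step: step 4

Assumption 1: the sense of induction of the cinchona ammonium group in step 4 cannot be predicted reliably; O-methylquinine or O-methylquinidine (from the parent alkaloid, NaH/MeI; SMILES COC1=CC2=C(C=CN=C2C=C1)C(C3CC4CCN3CC4C=C)OC) is used, and a trial shows which pseudo-enantiomer gives the required sense.

Assumption 2: the enolate face chosen by the (camphorsulfonyl)oxaziridine in step 7 is likewise to be settled by a trial; the (+)-(2R,8aS) reagent is written and its commercially available enantiomer is the alternative.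

Assumption 3: formaldehyde is delivered as paraformaldehyde.

**Route**

Step 1
Reactants: 1 geranylacetone, (5E)-6,10-dimethylundeca-5,9-dien-2-one
Product: 2 (5E,9E)-11-hydroxy-6,10-dimethylundeca-5,9-dien-2-one
Conditions: SeO2 (cat.), t-BuOOH, salicylic acid (cat.), CH2Cl2, 0 °C → rt
Reagents that add atoms: tert-butyl hydroperoxide, CC(C)(C)OO (oxygen source, relayed by selenium dioxide, O=[Se]=O)
Why: SeO2-catalysed allylic oxidation (ene reaction, then [2,3]-sigmatropic shift) should attack the (E)-methyl group of the terminal trisubstituted alkene, the most electron-rich and least hindered ene partner, with retention of the E geometry, while the ketone α-positions are not touched at room temperature; any enal from over-oxidation is removed by chromatography.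

Step 2
Reactants: 2 (5E,9E)-11-hydroxy-6,10-dimethylundeca-5,9-dien-2-one
Product: 3 (5E,9E)-11-(tert-butyldimethylsilyloxy)-6,10-dimethylundeca-5,9-dien-2-one
Conditions: TBSCl, imidazole, DMF, rt
Reagents that add atoms: tert-butyldimethylsilyl chloride, CC(C)(C)[Si](C)(C)Cl
Why: Standard silylation of a primary alcohol; the TBS ether should withstand LDA, NBS at low temperature, carbonate, the titanium reagent and the enolate oxidation and is removed only in step 8.

Step 3
Reactants: 3 (5E,9E)-11-(tert-butyldimethylsilyloxy)-6,10-dimethylundeca-5,9-dien-2-one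
Product: 5 (5E,9E)-1-bromo-11-(tert-butyldimethylsilyloxy)-6,10-dimethylundeca-5,9-dien-2-one, via trimethylsilyl enol ether 4 (not isolated)
Conditions: LDA, TMSCl, THF, −78 °C; volatiles removed; then NBS, NaHCO3, THF, −78 → 0 °C
Reagents that add atoms: N-bromosuccinimide, O=C1CCC(=O)N1Br (Br in 5); chlorotrimethylsilane, C[Si](C)(C)Cl (silyl group of 4 only)
Why: Kinetic deprotonation with LDA in the presence of TMSCl takes the methyl protons of the methyl ketone, and the resulting terminal silyl enol ether is brominated by NBS at −78 °C far faster than the two trisubstituted alkenes (regioselective α-bromination through a silyl enol ether).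

Step 4
Reactants: 5 (5E,9E)-1-bromo-11-(tert-butyldimethylsilyloxy)-6,10-dimethylundeca-5,9-dien-2-one; 6 cyclohexane-1,3-dione; 7 formaldehyde (as paraformaldehyde)
Product: 11 (2S)-2-[(4E,8E)-10-(tert-butyldimethylsilyloxy)-5,9-dimethyldeca-4,8-dienoyl]-3,5,6,7-tetrahydro-1-benzofuran-4(2H)-one, via cinchona ammonium bromide 8 (not isolated), via 2-methylenecyclohexane-1,3-dione 9 (not isolated), via ammonium enolate betaine 10 (not isolated)
Conditions: O-methylquinine or O-methylquinidine (1.05 equiv; pseudo-enantiomer chosen for the 2S configuration of 11), MeCN, rt; then Cs2CO3 (1.2 equiv), 4 Å MS, (CH2O)n, slow addition of 6, MeCN, 0 °C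
Reagents that add atoms: none
Why: Proposed new method: base-mediated Knoevenagel condensation of 6 with 7 gives the s-cis oxadiene 9 (C3–C3a), the ylide formed by deprotonation of 8 adds to its methylene terminus (C2–C3) to give betaine 10, and the dione enolate oxygen then displaces the quinuclidine nitrogen from C2 (O1–C2). The closest known reaction types are the three-component synthesis of 2-acyl-2,3-dihydrofurans from cyclic 1,3-diones, aldehydes and pyridinium ylides, and the cinchona ammonium-ylide cyclopropanations and [4+1] annulations of o-quinone methides. The dihydrofuran ring closes by 5-exo-tet O-alkylation, which should be preferred over 3-exo-tet C-alkylation as in the pyridinium series, and a spirocyclopropane formed none the less is doubly activated and can be reopened by the released amine at the acyl-bearing carbon back to 10. C2 is set in this invertive closure: the ammonium-bearing carbon of 10 is acidic and equilibrates between its epimers, so the (S)-product should drain from the faster-closing (R)-betaine under control of the cinchona framework (dynamic kinetic resolution). The step needs ylide addition to 9 to outrun attack of a second dione on 9 and direct alkylation of the dione by the bromoketone; complete prior conversion of 5 into 8 and slow addition of 6 to an excess of ylide should secure this. Solid Cs2CO3 in MeCN at 0 °C with sieves deprotonates the ammonium salt but should not enolise the far less acidic α-alkoxy ketone 11, which protects C2 from racemisation, and the amine is recovered.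

Step 5
Reactants: 11 (2S)-2-[(4E,8E)-10-(tert-butyldimethylsilyloxy)-5,9-dimethyldeca-4,8-dienoyl]-3,5,6,7-tetrahydro-1-benzofuran-4(2H)-one
Product: 12 (2S)-2-[(2S,5E,9E)-11-(tert-butyldimethylsilyloxy)-2-hydroxy-6,10-dimethylundeca-5,9-dien-2-yl]-3,5,6,7-tetrahydro-1-benzofuran-4(2H)-one
Conditions: MeTi(OiPr)3 (commercial solution, 2 equiv), THF, −40 → 0 °C
Reagents that add atoms: methyltitanium triisopropoxide, C[Ti](OC(C)C)(OC(C)C)OC(C)C
Why: Non-chelating organotitanium addition: the reagent is weakly Lewis acidic and O1 is a poorly basic vinylogous-ester oxygen, so the polar Felkin–Anh transition state (C2–O1 anti to the incoming methyl, which passes C2–H) should operate and set C1′ as S, while the non-basic reagent neither enolises the α-alkoxy ketone nor attacks the vinylogous ester carbonyl.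

Step 6
Reactants: 12 (2S)-2-[(2S,5E,9E)-11-(tert-butyldimethylsilyloxy)-2-hydroxy-6,10-dimethylundeca-5,9-dien-2-yl]-3,5,6,7-tetrahydro-1-benzofuran-4(2H)-one
Product: 13 (2S)-2-[(2S,5E,9E)-11-(tert-butyldimethylsilyloxy)-6,10-dimethyl-2-(triethylsilyloxy)undeca-5,9-dien-2-yl]-3,5,6,7-tetrahydro-1-benzofuran-4(2H)-one
Conditions: TESOTf, 2,6-lutidine, CH2Cl2, −78 °C
Reagents that add atoms: triethylsilyl trifluoromethanesulfonate, CC[Si](CC)(CC)OS(=O)(=O)C(F)(F)F
Why: Silyl triflate/2,6-lutidine silylation of a hindered tertiary alcohol; the ether removes the acidic OH before enolate formation and keeps a C1′ alkoxide from attacking the vinylogous ester at C7a.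

Step 7
Reactants: 13 (2S)-2-[(2S,5E,9E)-11-(tert-butyldimethylsilyloxy)-6,10-dimethyl-2-(triethylsilyloxy)undeca-5,9-dien-2-yl]-3,5,6,7-tetrahydro-1-benzofuran-4(2H)-one
Product: 14 (2S,5R)-2-[(2S,5E,9E)-11-(tert-butyldimethylsilyloxy)-6,10-dimethyl-2-(triethylsilyloxy)undeca-5,9-dien-2-yl]-5-hydroxy-3,5,6,7-tetrahydro-1-benzofuran-4(2H)-one
Conditions: LDA (1.2 equiv), THF, −78 °C; (+)-(2R,8aS)-(camphorsulfonyl)oxaziridine, −78 → −40 °C; AcOH
Reagents that add atoms: (+)-(2R,8aS)-(camphorsulfonyl)oxaziridine, CC1(C)[C@@H]2CC[C@]13CS(=O)(=O)[N@]4O[C@@]34C2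
Why: Kinetic deprotonation of the vinylogous ester with LDA at −78 °C takes the α′ proton at C5 and not the γ proton at C7, and the oxaziridine transfers oxygen to one face of this enolate under reagent control (asymmetric enolate hydroxylation, Davis oxidation) to set C5, C2 being too remote to interfere and the hindered sulfonimine by-product being inert to the enolate.

Step 8
Reactants: 14 (2S,5R)-2-[(2S,5E,9E)-11-(tert-butyldimethylsilyloxy)-6,10-dimethyl-2-(triethylsilyloxy)undeca-5,9-dien-2-yl]-5-hydroxy-3,5,6,7-tetrahydro-1-benzofuran-4(2H)-one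
Product: 15 (2S,5R)-2-[(2S,5E,9E)-2,11-dihydroxy-6,10-dimethylundeca-5,9-dien-2-yl]-5-hydroxy-3,5,6,7-tetrahydro-1-benzofuran-4(2H)-one
Conditions: HF·pyridine, pyridine, THF, 0 °C → rt
Reagents that add atoms: none
Why: Fluoride cleaves both Si–O bonds (primary TBS and tertiary TES ether), and the pyridine buffer keeps the medium mild enough for the base-sensitive α-ketol at C5 and for the acid-sensitive tertiary alcohol next to the C4′ alkene.

Step 9
Reactants: 15 (2S,5R)-2-[(2S,5E,9E)-2,11-dihydroxy-6,10-dimethylundeca-5,9-dien-2-yl]-5-hydroxy-3,5,6,7-tetrahydro-1-benzofuran-4(2H)-one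
Product: 16 (2E,6E,10S)-10-hydroxy-10-[(2S,5R)-5-hydroxy-4-oxo-2,3,4,5,6,7-hexahydro-1-benzofuran-2-yl]-2,6-dimethylundeca-2,6-dienal
Conditions: TEMPO (cat.), PhI(OAc)2, CH2Cl2, rt
Reagents that add atoms: none
Why: The oxoammonium salt generated from TEMPO and PhI(OAc)2 oxidises the primary allylic alcohol much faster than the secondary α-ketol and leaves the tertiary alcohol alone, stopping at the (E)-enal without isomerisation.

Step 10
Reactants: 16 (2E,6E,10S)-10-hydroxy-10-[(2S,5R)-5-hydroxy-4-oxo-2,3,4,5,6,7-hexahydro-1-benzofuran-2-yl]-2,6-dimethylundeca-2,6-dienal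
Product: 17 (2E,6E,10S)-10-hydroxy-10-[(2S,5R)-5-hydroxy-4-oxo-2,3,4,5,6,7-hexahydro-1-benzofuran-2-yl]-2,6-dimethylundeca-2,6-dienoic acid (CNP0117600.1)
Conditions: NaClO2, NaH2PO4, 2-methyl-2-butene, t-BuOH/H2O, 0 °C → rt
Reagents that add atoms: sodium chlorite, [Na+].[O-]Cl=O
Why: Pinnick oxidation converts the enal into the acid under weakly acidic conditions that do not epimerise C5, and 2-methyl-2-butene traps HOCl before it can reach the alkenes or the enol ether.

**Compound list**

1 | geranylacetone, (5E)-6,10-dimethylundeca-5,9-dien-2-one | CC(C)=CCC/C(C)=C/CCC(C)=O | starting material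
2 | (5E,9E)-11-hydroxy-6,10-dimethylundeca-5,9-dien-2-one | C/C(=C\CCC(C)=O)CC/C=C(\C)CO | intermediate
3 | (5E,9E)-11-(tert-butyldimethylsilyloxy)-6,10-dimethylundeca-5,9-dien-2-one | C/C(=C\CCC(C)=O)CC/C=C(\C)CO[Si](C)(C)C(C)(C)C | intermediate
4 | tert-butyl{[(2E,6E)-2,6-dimethyl-10-(trimethylsilyloxy)undeca-2,6,10-trien-1-yl]oxy}dimethylsilane (kinetic silyl enol ether) | C/C(=C\CCC(=C)O[Si](C)(C)C)CC/C=C(\C)CO[Si](C)(C)C(C)(C)C | intermediate (not isolated)
5 | (5E,9E)-1-bromo-11-(tert-butyldimethylsilyloxy)-6,10-dimethylundeca-5,9-dien-2-one | C/C(=C\CCC(=O)CBr)CC/C=C(\C)CO[Si](C)(C)C(C)(C)C | intermediate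
6 | cyclohexane-1,3-dione | O=C1CCCC(=O)C1 | starting material
7 | formaldehyde (used as paraformaldehyde) | C=O | starting material
8 | N-[(5E,9E)-11-(tert-butyldimethylsilyloxy)-6,10-dimethyl-2-oxoundeca-5,9-dien-1-yl]-O-methylquininium or -quinidinium bromide (alkylated at the quinuclidine nitrogen; the cinchona unit, a single pseudo-enantiomer, is drawn without stereodescriptors throughout) | COC1=CC2=C(C=CN=C2C=C1)C(C3CC4CC[N+]3(CC(=O)CC/C=C(C)/CC/C=C(\C)CO[Si](C)(C)C(C)(C)C)CC4C=C)OC.[Br-] | intermediate (not isolated)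
9 | 2-methylenecyclohexane-1,3-dione | C=C1C(=O)CCCC1=O | intermediate (not isolated)
10 | 2-[(2R,6E,10E)-12-(tert-butyldimethylsilyloxy)-7,11-dimethyl-2-(O-methylquininium-1-yl or O-methylquinidinium-1-yl)-3-oxododeca-6,10-dien-1-yl]-3-oxocyclohex-1-en-1-olate (reactive epimer, equilibrating with its C2 epimer) | COC1=CC2=C(C=CN=C2C=C1)C(C3CC4CC[N+]3([C@H](CC5=C([O-])CCCC5=O)C(=O)CC/C=C(C)/CC/C=C(\C)CO[Si](C)(C)C(C)(C)C)CC4C=C)OC | intermediate (not isolated)
11 | (2S)-2-[(4E,8E)-10-(tert-butyldimethylsilyloxy)-5,9-dimethyldeca-4,8-dienoyl]-3,5,6,7-tetrahydro-1-benzofuran-4(2H)-one | C/C(=C\CCC(=O)[C@@H]1CC2=C(CCCC2=O)O1)CC/C=C(\C)CO[Si](C)(C)C(C)(C)C | intermediate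
12 | (2S)-2-[(2S,5E,9E)-11-(tert-butyldimethylsilyloxy)-2-hydroxy-6,10-dimethylundeca-5,9-dien-2-yl]-3,5,6,7-tetrahydro-1-benzofuran-4(2H)-one | C/C(=C\CC[C@](C)(O)[C@@H]1CC2=C(CCCC2=O)O1)CC/C=C(\C)CO[Si](C)(C)C(C)(C)C | intermediate
13 | (2S)-2-[(2S,5E,9E)-11-(tert-butyldimethylsilyloxy)-6,10-dimethyl-2-(triethylsilyloxy)undeca-5,9-dien-2-yl]-3,5,6,7-tetrahydro-1-benzofuran-4(2H)-one | C/C(=C\CC[C@](C)(O[Si](CC)(CC)CC)[C@@H]1CC2=C(CCCC2=O)O1)CC/C=C(\C)CO[Si](C)(C)C(C)(C)C | intermediate
14 | (2S,5R)-2-[(2S,5E,9E)-11-(tert-butyldimethylsilyloxy)-6,10-dimethyl-2-(triethylsilyloxy)undeca-5,9-dien-2-yl]-5-hydroxy-3,5,6,7-tetrahydro-1-benzofuran-4(2H)-one | C/C(=C\CC[C@](C)(O[Si](CC)(CC)CC)[C@@H]1CC2=C(CC[C@@H](O)C2=O)O1)CC/C=C(\C)CO[Si](C)(C)C(C)(C)C | intermediate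
15 | (2S,5R)-2-[(2S,5E,9E)-2,11-dihydroxy-6,10-dimethylundeca-5,9-dien-2-yl]-5-hydroxy-3,5,6,7-tetrahydro-1-benzofuran-4(2H)-one | C/C(=C\CC[C@](C)(O)[C@@H]1CC2=C(CC[C@@H](O)C2=O)O1)CC/C=C(\C)CO | intermediate
16 | (2E,6E,10S)-10-hydroxy-10-[(2S,5R)-5-hydroxy-4-oxo-2,3,4,5,6,7-hexahydro-1-benzofuran-2-yl]-2,6-dimethylundeca-2,6-dienal | C/C(=C\CC[C@](C)(O)[C@@H]1CC2=C(CC[C@@H](O)C2=O)O1)CC/C=C(\C)C=O | intermediate
17 | (2E,6E,10S)-10-hydroxy-10-[(2S,5R)-5-hydroxy-4-oxo-2,3,4,5,6,7-hexahydro-1-benzofuran-2-yl]-2,6-dimethylundeca-2,6-dienoic acid | C/C(=C\CC[C@](C)(O)[C@@H]1CC2=C(CC[C@@H](O)C2=O)O1)CC/C=C(\C)C(=O)O | target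

**Step count**

Total: 10 steps. Longest linear sequence: 10 steps (1 → 17); 6 and 7 enter in step 4.

**Steps most likely to fail**

Step 4 (proposed new method). The ring closure may proceed with poor facial control, C2 may racemise under the base, or the methylene dione may be consumed by a second dione or the dione by direct alkylation. The fallback uses known chemistry and sets out from 5, 6 and 7. Compound 5 is quaternised with pyridine to 1-[(5E,9E)-11-(tert-butyldimethylsilyloxy)-6,10-dimethyl-2-oxoundeca-5,9-dien-1-yl]pyridinium bromide F1. F1 is combined with 6, 7 and Et3N in MeCN in the established three-component pyridinium-ylide dihydrofuran synthesis (through 9) to give the racemic ketone F2. The enantiomers are separated by preparative chromatography on a chiral stationary phase. The (2R)-enantiomer F3 is racemised at C2 with DBU and returned to the separation, and the (2S)-enantiomer is 11, where the route is rejoined.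

Step 5. Facial selectivity may be poor if a chelated transition state competes with the Felkin–Anh one, which would give the (1′R)-epimer. The fallback exchanges the roles of the two ketone substituents so that chelation delivers the correct face. Bromoacetone replaces 5 under the conditions of step 4 with 6 and 7; this passes through 9, the N-(2-oxopropyl)-O-methylquininium or -quinidinium bromide F4 (the appropriate pseudo-enantiomer) and its betaine F5, and gives (2S)-2-acetyl-3,5,6,7-tetrahydro-1-benzofuran-4(2H)-one F6. The chain is taken from 3: haloform cleavage (NaOBr, dioxane/H2O, 0 °C) gives (4E,8E)-10-(tert-butyldimethylsilyloxy)-5,9-dimethyldeca-4,8-dienoic acid F7. Coupling with N-hydroxypyridine-2-thione (DCC) gives the Barton ester F8, and photolysis with CHI3 (Barton decarboxylative iodination) gives the homoallylic iodide F9. Magnesium in Et2O converts F9 into the Grignard reagent F10. Addition of F10 to F6 in CH2Cl2/Et2O at −78 °C in the presence of MgBr2·OEt2 should place the nucleophile on the C2–H side of the O1/C=O magnesium chelate and give 12, where the route is rejoined.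

Step 7. Facial selectivity at C5 may be poor, since reagent control on a cyclic dienolate is the only source of induction, and deprotonation at C7 may compete. The fallback sets out from 13. Mn(OAc)3-mediated α′-acetoxylation (benzene, reflux) gives the C5 acetate F11 as a mixture of C5 epimers. Lipase-catalysed hydrolysis, with an enzyme selected to cleave the (5R)-acetate, gives 14, where the route is rejoined. The untouched (5S)-acetate F12 is epimerised at C5 with mild base and resubmitted.

**Further compounds**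

F1 | step 4 | 1-[(5E,9E)-11-(tert-butyldimethylsilyloxy)-6,10-dimethyl-2-oxoundeca-5,9-dien-1-yl]pyridinium bromide | C/C(=C\CCC(=O)C[n+]1ccccc1)CC/C=C(\C)CO[Si](C)(C)C(C)(C)C.[Br-]
F2 | step 4 | (2RS)-2-[(4E,8E)-10-(tert-butyldimethylsilyloxy)-5,9-dimethyldeca-4,8-dienoyl]-3,5,6,7-tetrahydro-1-benzofuran-4(2H)-one (racemate) | C/C(=C\CCC(=O)C1CC2=C(CCCC2=O)O1)CC/C=C(\C)CO[Si](C)(C)C(C)(C)C
F3 | step 4 | (2R)-2-[(4E,8E)-10-(tert-butyldimethylsilyloxy)-5,9-dimethyldeca-4,8-dienoyl]-3,5,6,7-tetrahydro-1-benzofuran-4(2H)-one | C/C(=C\CCC(=O)[C@H]1CC2=C(CCCC2=O)O1)CC/C=C(\C)CO[Si](C)(C)C(C)(C)C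
F4 | step 5 | N-(2-oxopropyl)-O-methylquininium or -quinidinium bromide | COC1=CC2=C(C=CN=C2C=C1)C(C3CC4CC[N+]3(CC(C)=O)CC4C=C)OC.[Br-]
F5 | step 5 | 2-[(2R)-2-(O-methylquininium-1-yl or O-methylquinidinium-1-yl)-3-oxobutyl]-3-oxocyclohex-1-en-1-olate | COC1=CC2=C(C=CN=C2C=C1)C(C3CC4CC[N+]3([C@H](CC5=C([O-])CCCC5=O)C(C)=O)CC4C=C)OC
F6 | step 5 | (2S)-2-acetyl-3,5,6,7-tetrahydro-1-benzofuran-4(2H)-one | CC(=O)[C@@H]1CC2=C(CCCC2=O)O1
F7 | step 5 | (4E,8E)-10-(tert-butyldimethylsilyloxy)-5,9-dimethyldeca-4,8-dienoic acid | C/C(=C\CCC(=O)O)CC/C=C(\C)CO[Si](C)(C)C(C)(C)C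
F8 | step 5 | 2-thioxopyridin-1(2H)-yl (4E,8E)-10-(tert-butyldimethylsilyloxy)-5,9-dimethyldeca-4,8-dienoate | C/C(=C\CCC(=O)ON1C=CC=CC1=S)CC/C=C(\C)CO[Si](C)(C)C(C)(C)C
F9 | step 5 | tert-butyl{[(2E,6E)-9-iodo-2,6-dimethylnona-2,6-dien-1-yl]oxy}dimethylsilane | C/C(=C\CCI)CC/C=C(\C)CO[Si](C)(C)C(C)(C)C
F10 | step 5 | [(3E,7E)-9-(tert-butyldimethylsilyloxy)-4,8-dimethylnona-3,7-dien-1-yl]magnesium iodide | C/C(=C\CC[Mg]I)CC/C=C(\C)CO[Si](C)(C)C(C)(C)C
F11 | step 7 | (2S)-2-[(2S,5E,9E)-11-(tert-butyldimethylsilyloxy)-6,10-dimethyl-2-(triethylsilyloxy)undeca-5,9-dien-2-yl]-4-oxo-2,3,4,5,6,7-hexahydro-1-benzofuran-5-yl acetate (mixture of C5 epimers) | C/C(=C\CC[C@](C)(O[Si](CC)(CC)CC)[C@@H]1CC2=C(CCC(OC(C)=O)C2=O)O1)CC/C=C(\C)CO[Si](C)(C)C(C)(C)C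
F12 | step 7 | (2S,5S)-2-[(2S,5E,9E)-11-(tert-butyldimethylsilyloxy)-6,10-dimethyl-2-(triethylsilyloxy)undeca-5,9-dien-2-yl]-4-oxo-2,3,4,5,6,7-hexahydro-1-benzofuran-5-yl acetate | C/C(=C\CC[C@](C)(O[Si](CC)(CC)CC)[C@@H]1CC2=C(CC[C@H](OC(C)=O)C2=O)O1)CC/C=C(\C)CO[Si](C)(C)C(C)(C)C
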